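**Assumption:** the target has no stereocentre and no stereogenic double bond, so it is achiral and no enantioselective step is needed. The stereocentres in 5, 6 and 7 (racemic, diastereomer and tautomer mixtures) disappear on aromatisation. In all arene names C1 carries the carbonyl group and C6 the heptyl chain.

## Retrosynthetic overview
1. Target 19 comes from the dibenzyl-protected depside 18 by one global hydrogenolysis. Cutting the aryl ester C–O bond of 18 gives ring A acid 11 and ring B phenol 16.
2. Both 11 and 16 come from one resorcylate, 8, by complementary O-alkylation (4-OMe/2-OBn for ring A, 4-OBn/2-OMe for ring B) and ester exchange.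
3. 8 comes from cyclohexanedione ester 6 by aromatisation, 6 from keto diester 5 by Dieckmann-type Claisen closure, and 5 from enone 3 and dimethyl malonate 4 by an intermolecular Michael addition (the key C–C bond).
4. 3 comes from octanal 1 and the acetonyl ylide 2.
5. Ring order: the single carbocycle is built in step 2 and aromatised in step 3. It is then divided to serve as ring A and ring B, and no further ring is formed.

## Route

**Step 1**
Reactants: 1 octanal; 2 1-(triphenylphosphoranylidene)propan-2-one
Product: 3 (E)-undec-3-en-2-one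
Conditions: 2 (1.1 equiv), CH2Cl2, 40 °C, 16 h
Reagents that add atoms: none
Why: Wittig olefination with a ketone-stabilised ylide reacts only at the aldehyde and gives the E-enone (>95:5) without aldehyde self-condensation, and the alkene geometry is erased in step 2.

**Step 2**
Reactants: 3 (E)-undec-3-en-2-one; 4 dimethyl malonate
Product: 6 methyl 6-heptyl-2-hydroxy-4-oxocyclohex-2-ene-1-carboxylate, via keto diester Michael adduct 5 (not isolated)
Conditions: NaOMe (1.2 equiv), 4 (1.15 equiv), MeOH, rt then reflux, 4 h; then cold aq HCl to pH 3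
Reagents that add atoms: none
Why: The malonate enolate adds 1,4 to the enone (intermolecular Michael addition), and the methyl-ketone enolate of 5 then closes the six-membered ring on one ester (Dieckmann-type Claisen condensation), driven by the stabilised 1,3-dicarbonyl enolate, while the two new stereocentres need no control because step 3 removes them.

**Step 3**
Reactants: 6 methyl 6-heptyl-2-hydroxy-4-oxocyclohex-2-ene-1-carboxylate
Product: 8 methyl 6-heptyl-2,4-dihydroxybenzoate, via bromo enol-ketone 7 (not isolated)
Conditions: Br2 (1.0 equiv), DMF, 0 °C, 1 h; then 80 °C, 14 h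
Reagents that add atoms: bromine, BrBr (its bromine sits only in intermediate 7 and is lost again)
Why: Bromination of the enolised 1,3-dione at C3, thermal dehydrobromination and keto–enol tautomerisation (bromination–dehydrobromination aromatisation) give the resorcylate, and holding at 80 °C avoids loss of the ester by demethylation and decarboxylation.

**Step 4** (ring A branch)
Reactants: 8 methyl 6-heptyl-2,4-dihydroxybenzoate
Product: 9 methyl 6-heptyl-2-hydroxy-4-methoxybenzoate
Conditions: MeI (1.05 equiv), K2CO3 (1.1 equiv), acetone, reflux, 5 h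
Reagents that add atoms: iodomethane, CI
Why: This Williamson etherification is regioselective because the 2-OH is hydrogen-bonded to the ester carbonyl, so one equivalent of MeI alkylates only the more acidic, unhindered 4-OH.

**Step 5**
Reactants: 9 methyl 6-heptyl-2-hydroxy-4-methoxybenzoate
Product: 10 methyl 2-(benzyloxy)-6-heptyl-4-methoxybenzoate
Conditions: BnBr (1.3 equiv), K2CO3 (2 equiv), DMF, 65 °C, 12 h
Reagents that add atoms: benzyl bromide, BrCc1ccccc1
Why: Williamson etherification in a dipolar aprotic solvent with heating overcomes the chelation of the only remaining phenol.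

**Step 6**
Reactants: 10 methyl 2-(benzyloxy)-6-heptyl-4-methoxybenzoate
Product: 11 2-(benzyloxy)-6-heptyl-4-methoxybenzoic acid
Conditions: KOH (10 equiv), DMSO/H2O 4:1, 100 °C, 8 h; then cold 2 M HCl
Reagents that add atoms: potassium hydroxide, [K+].[OH-]
Why: Poorly solvated hydroxide in aqueous DMSO saponifies the di-ortho-substituted benzoate, and the ethers are inert to base.

**Step 7** (ring B branch)
Reactants: 8 methyl 6-heptyl-2,4-dihydroxybenzoate
Product: 12 methyl 4-(benzyloxy)-6-heptyl-2-hydroxybenzoate
Conditions: BnBr (1.05 equiv), K2CO3 (1.1 equiv), acetone, reflux, 6 h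
Reagents that add atoms: benzyl bromide, BrCc1ccccc1
Why: This Williamson etherification shows the same chelation-controlled selectivity as step 4 and masks the 4-OH temporarily.

**Step 8**
Reactants: 12 methyl 4-(benzyloxy)-6-heptyl-2-hydroxybenzoate
Product: 13 methyl 4-(benzyloxy)-6-heptyl-2-methoxybenzoate
Conditions: MeI (3 equiv), K2CO3 (2.5 equiv), DMF, 40 °C, closed flask, 16 h
Reagents that add atoms: iodomethane, CI
Why: Williamson methylation with excess reagent in DMF alkylates the only free, chelated phenol.

**Step 9**
Reactants: 13 methyl 4-(benzyloxy)-6-heptyl-2-methoxybenzoate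
Product: 14 4-(benzyloxy)-6-heptyl-2-methoxybenzoic acid
Conditions: KOH (10 equiv), DMSO/H2O 4:1, 100 °C, 8 h; then cold 2 M HCl
Reagents that add atoms: potassium hydroxide, [K+].[OH-]
Why: This is the same saponification of a hindered benzoate as in step 6, and both ethers survive.

**Step 10**
Reactants: 14 4-(benzyloxy)-6-heptyl-2-methoxybenzoic acid
Product: 15 6-heptyl-4-hydroxy-2-methoxybenzoic acid
Conditions: H2 (1 atm), 10% Pd/C, EtOAc, rt, 3 h
Reagents that add atoms: none
Why: Catalytic hydrogenolysis cleaves the benzyl ether under neutral conditions at room temperature, so the decarboxylation-prone hydroxy acid is not heated or exposed to acid.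

**Step 11**
Reactants: 15 6-heptyl-4-hydroxy-2-methoxybenzoic acid
Product: 16 benzyl 6-heptyl-4-hydroxy-2-methoxybenzoate
Conditions: BnBr (1.05 equiv), KHCO3 (1.5 equiv), DMF, rt to 40 °C, 16 h
Reagents that add atoms: benzyl bromide, BrCc1ccccc1
Why: KHCO3 deprotonates only the carboxylic acid, so SN2 carboxylate alkylation gives the benzyl ester and leaves the 4-OH free.

**Step 12**
Reactants: 11 2-(benzyloxy)-6-heptyl-4-methoxybenzoic acid; 16 benzyl 6-heptyl-4-hydroxy-2-methoxybenzoate
Product: 18 benzyl 4-{[2-(benzyloxy)-6-heptyl-4-methoxybenzoyl]oxy}-6-heptyl-2-methoxybenzoate, via mixed trifluoroacetic anhydride 17 (not isolated)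
Conditions: (CF3CO)2O (4 equiv), dry toluene, rt, 6 h
Reagents that add atoms: trifluoroacetic anhydride, O=C(OC(=O)C(F)(F)F)C(F)(F)F (its atoms sit only in intermediate 17)
Why: In this mixed-anhydride esterification the electron-rich, di-ortho-substituted aroyl trifluoroacetate has acylium character and so escapes the steric block to addition at carbonyl, and 16 offers a single hydroxyl as acceptor.

**Step 13**
Reactants: 18 benzyl 4-{[2-(benzyloxy)-6-heptyl-4-methoxybenzoyl]oxy}-6-heptyl-2-methoxybenzoate
Product: 19 4-[(6-heptyl-2-hydroxy-4-methoxybenzoyl)oxy]-6-heptyl-2-methoxybenzoic acid (target)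
Conditions: H2 (1 atm), 10% Pd/C, EtOAc, rt, 4 h
Reagents that add atoms: none
Why: Global catalytic hydrogenolysis removes the benzyl ether and benzyl ester together under neutral, non-nucleophilic conditions (no alcohol solvent), so the base- and alcohol-sensitive depside ester stays intact.

## Compound list
1 | octanal | CCCCCCCC=O | starting material
2 | 1-(triphenylphosphoranylidene)propan-2-one | CC(=O)C=P(c1ccccc1)(c1ccccc1)c1ccccc1 | starting material
3 | (E)-undec-3-en-2-one | CCCCCCC/C=C/C(C)=O | intermediate
4 | dimethyl malonate | COC(=O)CC(=O)OC | starting material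
5 | dimethyl 2-(2-oxoundecan-4-yl)propanedioate (racemic, formed in the flask) | CCCCCCCC(CC(C)=O)C(C(=O)OC)C(=O)OC | intermediate
6 | methyl 6-heptyl-2-hydroxy-4-oxocyclohex-2-ene-1-carboxylate (racemic, enol of the 2,4-dione) | CCCCCCCC1CC(=O)C=C(O)C1C(=O)OC | intermediate
7 | methyl 3-bromo-6-heptyl-2-hydroxy-4-oxocyclohex-2-ene-1-carboxylate (racemic, formed in the flask) | CCCCCCCC1CC(=O)C(Br)=C(O)C1C(=O)OC | intermediate
8 | methyl 6-heptyl-2,4-dihydroxybenzoate | CCCCCCCc1cc(O)cc(O)c1C(=O)OC | intermediate
9 | methyl 6-heptyl-2-hydroxy-4-methoxybenzoate | CCCCCCCc1cc(OC)cc(O)c1C(=O)OC | intermediate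
10 | methyl 2-(benzyloxy)-6-heptyl-4-methoxybenzoate | CCCCCCCc1cc(OC)cc(OCc2ccccc2)c1C(=O)OC | intermediate
11 | 2-(benzyloxy)-6-heptyl-4-methoxybenzoic acid | CCCCCCCc1cc(OC)cc(OCc2ccccc2)c1C(=O)O | intermediate
12 | methyl 4-(benzyloxy)-6-heptyl-2-hydroxybenzoate | CCCCCCCc1cc(OCc2ccccc2)cc(O)c1C(=O)OC | intermediate
13 | methyl 4-(benzyloxy)-6-heptyl-2-methoxybenzoate | CCCCCCCc1cc(OCc2ccccc2)cc(OC)c1C(=O)OC | intermediate
14 | 4-(benzyloxy)-6-heptyl-2-methoxybenzoic acid | CCCCCCCc1cc(OCc2ccccc2)cc(OC)c1C(=O)O | intermediate
15 | 6-heptyl-4-hydroxy-2-methoxybenzoic acid | CCCCCCCc1cc(O)cc(OC)c1C(=O)O | intermediate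
16 | benzyl 6-heptyl-4-hydroxy-2-methoxybenzoate | CCCCCCCc1cc(O)cc(OC)c1C(=O)OCc1ccccc1 | intermediate
17 | 2-(benzyloxy)-6-heptyl-4-methoxybenzoic trifluoroacetic anhydride (formed in the flask) | CCCCCCCc1cc(OC)cc(OCc2ccccc2)c1C(=O)OC(=O)C(F)(F)F | intermediate
18 | benzyl 4-{[2-(benzyloxy)-6-heptyl-4-methoxybenzoyl]oxy}-6-heptyl-2-methoxybenzoate | CCCCCCCc1cc(OC)cc(OCc2ccccc2)c1C(=O)Oc1cc(CCCCCCC)c(C(=O)OCc2ccccc2)c(OC)c1 | intermediate
19 | 4-[(6-heptyl-2-hydroxy-4-methoxybenzoyl)oxy]-6-heptyl-2-methoxybenzoic acid | CCCCCCCc1cc(OC)cc(O)c1C(=O)Oc1cc(CCCCCCC)c(C(=O)O)c(OC)c1 | target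

## Step count
Total steps: 13.
Longest linear sequence: 10 (steps 1, 2, 3, 7, 8, 9, 10, 11, 12, 13).

## Three steps most likely to fail, and fallbacks

**Step 3 (aromatisation).** The risks are partial ring bromination of 8, incomplete HBr loss, or ester loss on heating.

The fallback sets out from 6 and comes back at 8. It drives bromination to completion and removes the halogens afterwards, instead of stopping at one equivalent. Treating 6 with Br2 (3 equiv) in AcOH at rt gives the crystalline methyl 3,5-dibromo-6-heptyl-2,4-dihydroxybenzoate F1. Reductive dehalogenation (H2, 10% Pd/C, NaOAc, MeOH, rt) then gives 8.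

**Step 12 (depside coupling).** The risks are sluggish acylation by the hindered acid, competing trifluoroacetylation of 16, or benzyl loss in the acidic medium.

The fallback sets out from 11 (with 16) and comes back at 18. It replaces the acidic in-situ activation by an isolated acyl halide and base-mediated nucleophilic catalysis. Oxalyl chloride with catalytic DMF in CH2Cl2 (0 °C to rt) converts 11 into 2-(benzyloxy)-6-heptyl-4-methoxybenzoyl chloride F2. After evaporation, F2 is combined with 16, Et3N and catalytic DMAP in CH2Cl2 to give 18.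

**Step 9 (saponification of the di-ortho-substituted ester; the same risk applies to step 6).** The risks are incomplete hydrolysis or aryl ether cleavage on prolonged heating.

The fallback sets out from 13 and comes back at 14. It avoids attack of hydroxide at the hindered carbonyl by a redox detour:
- LiAlH4 in THF (0 °C to rt) gives [4-(benzyloxy)-6-heptyl-2-methoxyphenyl]methanol F3.
- MnO2 in CH2Cl2 oxidises F3 to 4-(benzyloxy)-6-heptyl-2-methoxybenzaldehyde F4.
- Pinnick oxidation (NaClO2, NaH2PO4, 2-methylbut-2-ene, t-BuOH/H2O) gives 14.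

## Further compounds
F1 | step 3 | methyl 3,5-dibromo-6-heptyl-2,4-dihydroxybenzoate | CCCCCCCc1c(Br)c(O)c(Br)c(O)c1C(=O)OC
F2 | step 12 | 2-(benzyloxy)-6-heptyl-4-methoxybenzoyl chloride | CCCCCCCc1cc(OC)cc(OCc2ccccc2)c1C(Cl)=O
F3 | step 9 | [4-(benzyloxy)-6-heptyl-2-methoxyphenyl]methanol | CCCCCCCc1cc(OCc2ccccc2)cc(OC)c1CO
F4 | step 9 | 4-(benzyloxy)-6-heptyl-2-methoxybenzaldehyde | CCCCCCCc1cc(OCc2ccccc2)cc(OC)c1C=O
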